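**Retrosynthetic overview**

- The acid comes from its methyl ester, and the ester from one [3+2] annulation of an open-chain triethylsilyl peroxyketal (carrying the whole side chain) with methyl 3-methylbut-3-enoate. This single step makes ring bonds C4–C5 and O2–C3.
- Enabling feature: in the 1,2-dioxolane, C5 (bonded to O1, CH3 and the side chain) is a ketone-level carbon, and C3 (CH3, CH2CO2H) is a tertiary carbon that can carry a cation. Only the C4 methylene lies between them, so the ring is a C5–O1–O2 peroxycarbenium unit plus a C4=C3 isobutene unit.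
- The peroxyketal comes from a dimethyl ketal (perhydrolysis, silylation). The ketal comes from a C9 ketal aldehyde and a phenylpentenyl tetrazolyl sulfone by Julia–Kocienski olefination at C7'=C8' of the side chain.
- The side-chain methyl centre C2' comes from a copper-catalysed asymmetric conjugate addition of MeMgBr to an enone made from methyl 6-oxohexanoate. The E-styrene comes from a Johnson–Claisen rearrangement.
- Ring order: the phenyl ring is bought; the dioxolane is the only ring made and is closed last but one (step 12).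

Key step: step 12

Assumption: the ligand in step 6 is written in one enantiomeric form; which mirror-image form gives (6R) is settled by a first test run, and the other form is used if needed. A first test run also settles which mirror-image form of the catalyst in step 12 gives (3S,5R).

**Step 1**
Reactants: 1 1-phenylprop-2-en-1-ol (racemic); 2 triethyl orthoacetate
Product: 4 ethyl (4E)-5-phenylpent-4-enoate, via mixed ketene acetal 3 (not isolated)
Conditions: 2 (5 equiv), EtCO2H (cat.), 140 °C, EtOH distilled off
Reagents that add atoms: none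
Why: Johnson–Claisen rearrangement, in which the chair-like [3,3] shift of ketene acetal 3 places phenyl equatorial and should give the E-alkene.

**Step 2**
Reactants: 4 ethyl (4E)-5-phenylpent-4-enoate
Product: 5 (4E)-5-phenylpent-4-en-1-ol
Conditions: LiAlH4, THF, 0 °C; then H2O, aq. NaOH
Reagents that add atoms: none
Why: Hydride reduction of an ester to the primary alcohol; the isolated styrenyl alkene is inert to LiAlH4.

**Step 3**
Reactants: 5 (4E)-5-phenylpent-4-en-1-ol
Product: 6 1-phenyl-5-{[(4E)-5-phenylpent-4-en-1-yl]sulfanyl}-1H-tetrazole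
Conditions: 1-phenyl-1H-tetrazole-5-thiol, PPh3, iPrO2C–N=N–CO2iPr, THF, 0 °C → rt
Reagents that add atoms: 1-phenyl-1H-tetrazole-5-thiol, Sc1nnnn1-c1ccccc1
Why: Mitsunobu thioetherification of a primary alcohol with the acidic tetrazolethiol (SN2 at CH2).

**Step 4**
Reactants: 6 1-phenyl-5-{[(4E)-5-phenylpent-4-en-1-yl]sulfanyl}-1H-tetrazole
Product: 7 1-phenyl-5-{[(4E)-5-phenylpent-4-en-1-yl]sulfonyl}-1H-tetrazole
Conditions: (NH4)6Mo7O24·4H2O (cat.), 30% aq. H2O2, EtOH, 0 °C → rt
Reagents that add atoms: hydrogen peroxide, OO
Why: Molybdate-catalysed peroxide oxidation of a sulfide to the sulfone, the usual entry to Julia–Kocienski reagents, which should spare the 1,2-disubstituted alkene.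

**Step 5**
Reactants: 8 methyl 6-oxohexanoate; 9 1-(triphenyl-λ5-phosphanylidene)propan-2-one
Product: 10 methyl (6E)-8-oxonon-6-enoate
Conditions: CH2Cl2, rt
Reagents that add atoms: none
Why: Wittig olefination with a stabilised ylide, which reacts only at the aldehyde and should give the E-enone.

**Step 6**
Reactants: 10 methyl (6E)-8-oxonon-6-enoate
Product: 11 methyl (6R)-6-methyl-8-oxononanoate
Conditions: MeMgBr (1.2 equiv), CuBr·SMe2 (5 mol%), (R)-1-[(S)-2-(diphenylphosphino)ferrocenyl]ethyldicyclohexylphosphine (6 mol%), tBuOMe, −75 °C; then MeOH, aq. NH4Cl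
Reagents that add atoms: methylmagnesium bromide, C[Mg]Br
Why: Copper-catalysed asymmetric conjugate addition of a Grignard reagent to an acyclic 3-alken-2-one, in which the copper–ferrocenyl diphosphine complex must deliver methyl to the Re face of C6 to set (6R); at −75 °C the ester should not be attacked.

**Step 7**
Reactants: 11 methyl (6R)-6-methyl-8-oxononanoate
Product: 12 methyl (6R)-8,8-dimethoxy-6-methylnonanoate
Conditions: HC(OMe)3, MeOH, p-TsOH·H2O (cat.), rt; then Et3N
Reagents that add atoms: trimethyl orthoformate, COC(OC)OC; methanol, CO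
Why: Acid-catalysed ketalisation driven by the orthoester; the ketal protects the ketone through steps 8 and 9 and is itself the precursor of the peroxyketal.

**Step 8**
Reactants: 12 methyl (6R)-8,8-dimethoxy-6-methylnonanoate
Product: 13 (6R)-8,8-dimethoxy-6-methylnonanal
Conditions: iBu2AlH (1.05 equiv), CH2Cl2, −78 °C; then MeOH, aq. potassium sodium tartrate
Reagents that add atoms: none
Why: Partial reduction of a methyl ester to the aldehyde with one equivalent of iBu2AlH at −78 °C; the dimethyl ketal is inert to hydride.

**Step 9**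
Reactants: 7 1-phenyl-5-{[(4E)-5-phenylpent-4-en-1-yl]sulfonyl}-1H-tetrazole; 13 (6R)-8,8-dimethoxy-6-methylnonanal
Product: 14 (4R,9E,13E)-2,2-dimethoxy-4-methyl-14-phenyltetradeca-9,13-diene
Conditions: 7, KN(SiMe3)2, MeOCH2CH2OMe, −60 °C; then 13, −60 °C → rt; aq. NH4Cl
Reagents that add atoms: none
Why: Julia–Kocienski olefination of an unbranched aldehyde with a metalated phenyltetrazolyl sulfone, which with potassium in a coordinating ether should favour the E-alkene at C9=C10; ketal and styrene are inert to the base.

**Step 10**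
Reactants: 14 (4R,9E,13E)-2,2-dimethoxy-4-methyl-14-phenyltetradeca-9,13-diene
Product: 15 (4R,9E,13E)-2-hydroperoxy-2-methoxy-4-methyl-14-phenyltetradeca-9,13-diene (both C2 epimers)
Conditions: H2O2 (anhydrous, in Et2O, excess), pyridinium p-toluenesulfonate (cat.), 0 °C; then NaHCO3
Reagents that add atoms: hydrogen peroxide, OO
Why: Acid-catalysed perhydrolysis of a dimethyl ketal (exchange of one methoxy group for hydroperoxide, driven by excess H2O2); the new C2 centre forms as both epimers, which does not matter because it becomes planar in step 12.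

**Step 11**
Reactants: 15 (4R,9E,13E)-2-hydroperoxy-2-methoxy-4-methyl-14-phenyltetradeca-9,13-diene
Product: 16 triethyl{[(4R,9E,13E)-2-methoxy-4-methyl-14-phenyltetradeca-9,13-dien-2-yl]peroxy}silane (both C2 epimers)
Conditions: Et3SiCl, imidazole, DMF, 0 °C
Reagents that add atoms: chlorotriethylsilane, CC[Si](Cl)(CC)CC
Why: O-Silylation of the hydroperoxide with a chlorosilane and imidazole, which gives the silyl peroxide whose distal oxygen can later close the ring with loss of the silyl group.

**Step 12**
Reactants: 16 triethyl{[(4R,9E,13E)-2-methoxy-4-methyl-14-phenyltetradeca-9,13-dien-2-yl]peroxy}silane; 17 methyl 3-methylbut-3-enoate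
Product: 20 methyl 2-[(3S,5R)-3,5-dimethyl-5-[(2R,7E,11E)-2-methyl-12-phenyldodeca-7,11-dien-1-yl]-1,2-dioxolan-3-yl]acetate, via peroxycarbenium ion 18 (not isolated), via tertiary carbocation 19 (not isolated)
Conditions: 17 (5 equiv), imidodiphosphorimidate acid HN[P(=NSO2CF3)(O2C20H10Ar2)]2 (Ar = 3,5-(CF3)2C6H3, both binaphthyl units of like configuration, whichever enantiomer leads to (3S,5R)-20; 5 mol%), toluene, −78 °C; then Et3N
Reagents that add atoms: none
Why: Proposed new method: the chiral acid (and, after the first turnover, its silylated form) takes methoxide from 16 to give peroxycarbenium ion 18 paired with the confined imidodiphosphorimidate anion, the CH2 terminus of 17 adds to the cationic carbon (C4–C5 bond) to give tertiary cation 19, the distal silylperoxy oxygen captures it (O2–C3 bond) and Et3Si+ returns to the anion, so that Et3SiOMe is the only co-product. The closest known reaction type is the SnCl4- or TiCl4-promoted [3+2] annulation of triethylsilyl peroxyketals with 1,1-disubstituted alkenes to 3,3,5,5-tetrasubstituted 1,2-dioxolanes, which is not enantioselective; counteranion-directed additions of alkenes and silyl nucleophiles to oxocarbenium ions under imidodiphosphorimidate catalysis are the ground for expecting control. The one ring formed, the 1,2-dioxolane, closes by oxygen capture of a discrete tertiary carbocation, a five-membered cation–nucleophile closure (formally 5-endo with respect to the former C=C bond) within a stepwise cationic annulation. C5 is set in the C–C bond formation, in which the anion must leave open the Si face of the C=O+ unit (priorities O, CH2, CH3) although its flanks differ only as CH3 and CH2CH(CH3)R, and C3 is set in the ring closure inside the same ion pair, in which CH2CO2Me must end up cis to the C5 methyl; the resident C2' centre is too remote to bias either event, so both are catalyst-controlled. The step needs site selectivity for 17 over the two 1,2-disubstituted alkenes of the side chain, secured by the 1,1-disubstitution of 17 (attack at CH2, charge at the tertiary carbon) and by its excess at −78 °C, and it needs ring closure to outrun proton loss from 19, which the 1,3-placement of the peroxide oxygen favours.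

**Step 13**
Reactants: 20 methyl 2-[(3S,5R)-3,5-dimethyl-5-[(2R,7E,11E)-2-methyl-12-phenyldodeca-7,11-dien-1-yl]-1,2-dioxolan-3-yl]acetate
Product: 21 2-[(3S,5R)-3,5-dimethyl-5-[(2R,7E,11E)-2-methyl-12-phenyldodeca-7,11-dien-1-yl]-1,2-dioxolan-3-yl]acetic acid
Conditions: LiOH, THF/H2O, 0 °C → rt; then 1 M HCl to pH 3
Reagents that add atoms: lithium hydroxide, [Li+].[OH-]
Why: Saponification of the methyl ester; the dioxolane has no hydrogen on C3 or C5 and so cannot fragment by base-induced O–O cleavage, and hydroxide attack at the ester carbonyl should outpace enolisation and β-elimination of the peroxide.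

**Compound list**

1 | 1-phenylprop-2-en-1-ol (racemic) | C=CC(O)c1ccccc1 | starting material
2 | triethyl orthoacetate | CC(OCC)(OCC)OCC | starting material
3 | 1-ethoxy-1-[(1-phenylprop-2-en-1-yl)oxy]ethene (mixed ketene acetal) | C=C(OCC)OC(C=C)c1ccccc1 | intermediate (not isolated)
4 | ethyl (4E)-5-phenylpent-4-enoate | CCOC(=O)CC/C=C/c1ccccc1 | intermediate
5 | (4E)-5-phenylpent-4-en-1-ol | OCCC/C=C/c1ccccc1 | intermediate
6 | 1-phenyl-5-{[(4E)-5-phenylpent-4-en-1-yl]sulfanyl}-1H-tetrazole | c1ccccc1-n1nnnc1SCCC/C=C/c1ccccc1 | intermediate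
7 | 1-phenyl-5-{[(4E)-5-phenylpent-4-en-1-yl]sulfonyl}-1H-tetrazole | c1ccccc1-n1nnnc1S(=O)(=O)CCC/C=C/c1ccccc1 | intermediate
8 | methyl 6-oxohexanoate | COC(=O)CCCCC=O | starting material
9 | 1-(triphenyl-λ5-phosphanylidene)propan-2-one | CC(=O)C=P(c1ccccc1)(c1ccccc1)c1ccccc1 | starting material
10 | methyl (6E)-8-oxonon-6-enoate | COC(=O)CCCC/C=C/C(C)=O | intermediate
11 | methyl (6R)-6-methyl-8-oxononanoate | CC(=O)C[C@H](C)CCCCC(=O)OC | intermediate
12 | methyl (6R)-8,8-dimethoxy-6-methylnonanoate | COC(C)(OC)C[C@H](C)CCCCC(=O)OC | intermediate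
13 | (6R)-8,8-dimethoxy-6-methylnonanal | COC(C)(OC)C[C@H](C)CCCCC=O | intermediate
14 | (4R,9E,13E)-2,2-dimethoxy-4-methyl-14-phenyltetradeca-9,13-diene | COC(C)(OC)C[C@H](C)CCCC/C=C/CC/C=C/c1ccccc1 | intermediate
15 | (4R,9E,13E)-2-hydroperoxy-2-methoxy-4-methyl-14-phenyltetradeca-9,13-diene (both C2 epimers) | COC(C)(OO)C[C@H](C)CCCC/C=C/CC/C=C/c1ccccc1 | intermediate
16 | triethyl{[(4R,9E,13E)-2-methoxy-4-methyl-14-phenyltetradeca-9,13-dien-2-yl]peroxy}silane (both C2 epimers) | COC(C)(OO[Si](CC)(CC)CC)C[C@H](C)CCCC/C=C/CC/C=C/c1ccccc1 | intermediate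
17 | methyl 3-methylbut-3-enoate | COC(=O)CC(C)=C | starting material
18 | [(4R,9E,13E)-4-methyl-14-phenyltetradeca-9,13-dien-2-ylidene][(triethylsilyl)oxy]oxidanium (peroxycarbenium ion, paired with the catalyst anion) | CC(=[O+]O[Si](CC)(CC)CC)C[C@H](C)CCCC/C=C/CC/C=C/c1ccccc1 | intermediate (not isolated)
19 | (7R,12E,16E)-1-methoxy-3,5,7-trimethyl-1-oxo-17-phenyl-5-[(triethylsilyl)peroxy]heptadeca-12,16-dien-3-ylium (tertiary carbocation, C5 configured as in 20) | C[C@H](CCCC/C=C/CC/C=C/c1ccccc1)C[C@](C)(C[C+](C)CC(=O)OC)OO[Si](CC)(CC)CC | intermediate (not isolated)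
20 | methyl 2-[(3S,5R)-3,5-dimethyl-5-[(2R,7E,11E)-2-methyl-12-phenyldodeca-7,11-dien-1-yl]-1,2-dioxolan-3-yl]acetate | C[C@H](CCCC/C=C/CC/C=C/c1ccccc1)C[C@]1(C)C[C@@](C)(CC(=O)OC)OO1 | intermediate
21 | 2-[(3S,5R)-3,5-dimethyl-5-[(2R,7E,11E)-2-methyl-12-phenyldodeca-7,11-dien-1-yl]-1,2-dioxolan-3-yl]acetic acid | C[C@H](CCCC/C=C/CC/C=C/c1ccccc1)C[C@]1(C)C[C@@](C)(CC(=O)O)OO1 | target

**Step count**

Total: 13 steps. Longest linear sequence: 9 steps (steps 5–13 from 8, or steps 1–4 and 9–13 from 1).

**Steps most likely to fail**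

1. Step 12 (proposed new method). What may go wrong: no turnover of the silylium relay, weak facial discrimination at the peroxycarbenium carbon or in the ring closure, proton loss from the tertiary cation, or capture of the cation by a side-chain alkene. The fallback uses known reaction types and makes the two bonds in separate operations; it sets out from 16 and comes back at 20.
   - Methyl 3-methylbut-2-enoate is converted (LiN(iPr)2, Me3SiCl, THF, −78 °C) into the silyl dienolate [(1-methoxy-3-methylbuta-1,3-dien-1-yl)oxy]trimethylsilane F1.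
   - Me3SiOSO2CF3-catalysed vinylogous Mukaiyama-type addition of F1 to the peroxycarbenium ion from 16 (CH2Cl2, −78 °C) forms the C4–C5 bond and gives methyl (2E,7R,12E,16E)-3,5,7-trimethyl-17-phenyl-5-[(triethylsilyl)peroxy]heptadeca-2,12,16-trienoate F2.
   - HF·pyridine (THF, 0 °C) frees the hydroperoxide methyl (2E,7R,12E,16E)-5-hydroperoxy-3,5,7-trimethyl-17-phenylheptadeca-2,12,16-trienoate F3.
   - Et2NH in CF3CH2OH closes the ring by intramolecular conjugate addition (5-exo-trig) to the dioxolane ester as a mixture of its C3/C5 stereoisomers F4.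
   - This path gives up control of C3 and C5. Because of C2' the four isomers are diastereomers, and the (3S,5R) isomer 20 would have to be separated by preparative HPLC and assigned by NOE.

2. Step 10. What may go wrong: over-exchange to the geminal bis-hydroperoxide, acid-promoted rearrangement of the hydroperoxy ketal, or incomplete conversion in an exchange equilibrium. The fallback sets out from 14 and comes back at 15.
   - Me3SiOSO2CF3 and iPr2NEt (CH2Cl2, −20 °C) eliminate methanol to the methyl enol ether (4R,9E,13E)-2-methoxy-4-methyl-14-phenyltetradeca-1,9,13-triene F5 (with some of its 2-ene isomer, which reacts the same way).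
   - Addition of anhydrous H2O2 across the enol ether (pyridinium p-toluenesulfonate cat., Et2O, −20 °C) is irreversible and should give 15 without an exchange equilibrium.

3. Step 6. What may go wrong: insufficient enantioselectivity, or competing 1,2-addition and attack at the ester. The fallback takes the stereocentre from the chiral pool. It sets out from none of the numbered compounds: it replaces 8–11 by commercial (R)-citronellal F6 and comes back at 12.
   - MeMgBr (Et2O, 0 °C) gives (4R)-4,8-dimethylnon-7-en-2-ol F7.
   - Swern oxidation gives (4R)-4,8-dimethylnon-7-en-2-one F8.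
   - HC(OMe)3, MeOH and p-TsOH give (6R)-8,8-dimethoxy-2,6-dimethylnon-2-ene F9.
   - Ozonolysis (O3, CH2Cl2, pyridine, −78 °C) gives (4R)-6,6-dimethoxy-4-methylheptanal F10.
   - Wittig reaction with methyl (triphenylphosphoranylidene)acetate gives methyl (2E,6R)-8,8-dimethoxy-6-methylnon-2-enoate F11.
   - Hydrogenation (H2, Pd/C, EtOAc, trace Et3N) gives 12.

**Further compounds**

F1 | step 12 | [(1-methoxy-3-methylbuta-1,3-dien-1-yl)oxy]trimethylsilane (E/Z mixture) | COC(=CC(C)=C)O[Si](C)(C)C
F2 | step 12 | methyl (2E,7R,12E,16E)-3,5,7-trimethyl-17-phenyl-5-[(triethylsilyl)peroxy]heptadeca-2,12,16-trienoate (both C5 epimers) | COC(=O)/C=C(\C)CC(C)(OO[Si](CC)(CC)CC)C[C@H](C)CCCC/C=C/CC/C=C/c1ccccc1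
F3 | step 12 | methyl (2E,7R,12E,16E)-5-hydroperoxy-3,5,7-trimethyl-17-phenylheptadeca-2,12,16-trienoate (both C5 epimers) | COC(=O)/C=C(\C)CC(C)(OO)C[C@H](C)CCCC/C=C/CC/C=C/c1ccccc1
F4 | step 12 | methyl 2-{3,5-dimethyl-5-[(2R,7E,11E)-2-methyl-12-phenyldodeca-7,11-dien-1-yl]-1,2-dioxolan-3-yl}acetate (mixture of C3/C5 stereoisomers) | C[C@H](CCCC/C=C/CC/C=C/c1ccccc1)CC1(C)CC(C)(CC(=O)OC)OO1
F5 | step 10 | (4R,9E,13E)-2-methoxy-4-methyl-14-phenyltetradeca-1,9,13-triene | C=C(OC)C[C@H](C)CCCC/C=C/CC/C=C/c1ccccc1
F6 | step 6 | (R)-citronellal, (3R)-3,7-dimethyloct-6-enal | O=CC[C@H](C)CCC=C(C)C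
F7 | step 6 | (4R)-4,8-dimethylnon-7-en-2-ol (both C2 epimers) | CC(O)C[C@H](C)CCC=C(C)C
F8 | step 6 | (4R)-4,8-dimethylnon-7-en-2-one | CC(=O)C[C@H](C)CCC=C(C)C
F9 | step 6 | (6R)-8,8-dimethoxy-2,6-dimethylnon-2-ene | COC(C)(OC)C[C@H](C)CCC=C(C)C
F10 | step 6 | (4R)-6,6-dimethoxy-4-methylheptanal | COC(C)(OC)C[C@H](C)CCC=O
F11 | step 6 | methyl (2E,6R)-8,8-dimethoxy-6-methylnon-2-enoate | COC(C)(OC)C[C@H](C)CC/C=C/C(=O)OC
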